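## Retrosynthetic overview

1. The target comes from invertive bromination of a C3 propargylic alcohol; oxolane ring C (O7–C4) comes from 5-exo opening of a (3S,4S)-alkynyl epoxide by the C7 hydroxyl.
2. Oxocane ring B, with C9–OAc, C10–Br, O6–C12 and C13–Br, comes from a ring-expanding bromo-acetoxylation of a 2,5-cis oxolane (ring A, O6–C9): bromonium at C12=C13, bicyclic oxonium, acetate opens C9–O (proposed new step).
3. Ring A comes from 5-exo bromoetherification of the (9Z,12E)-dienyl acetonide through the acetal oxygen (sets C9 and C10).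
4. The C15 chain comes from C8–C9 alkylation of a sugar-derived epoxy triflate with the acetylide of (E)-hept-4-en-1-yne, then Z-semihydrogenation; the epoxide comes from Shi epoxidation of the E-enyne made by olefination of 2-deoxy-D-ribose acetonide (C6 and C7 from the sugar).
5. Ring order: A (transient oxolane), then B (oxocane, by expansion of A), then C (oxolane).

Assumption: target chain numbering (C1 = alkyne CH, C15 = methyl; O6 and O7 are the oxygens on C6 and C7) is used for all intermediates, and (3-bromoprop-1-yn-1-yl)triisopropylsilane, (E)-1-bromopent-2-ene and the L-fructose-derived Shi ketone are taken as catalogue chemicals.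

## Route

Step 1
Reactants: 1 2-deoxy-D-ribose
Product: 2 3,4-O-isopropylidene-2-deoxy-D-ribopyranose (lactol; anomer mixture)
Conditions: 2-methoxypropene, PPTS (cat.), EtOAc, 0 °C → rt
Reagents that add atoms: 2-methoxypropene COC(C)=C
Why: Acid-catalysed acetalisation; only the cis-3,4-diol of the pyranose can span a dioxolane, so the future C6/C7 diol is masked while the lactol stays free, and no stereocentre is formed.

Step 2
Reactants: 3 (3-bromoprop-1-yn-1-yl)triisopropylsilane; 4 triethyl phosphite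
Product: 5 diethyl [3-(triisopropylsilyl)prop-2-yn-1-yl]phosphonate
Conditions: neat, 120 °C, distil off EtBr
Reagents that add atoms: none
Why: Michaelis–Arbuzov reaction of a reactive propargylic bromide; the silyl cap blocks propargyl–allenyl isomerisation.

Step 3
Reactants: 2 3,4-O-isopropylidene-2-deoxy-D-ribopyranose; 5 diethyl [3-(triisopropylsilyl)prop-2-yn-1-yl]phosphonate
Product: 7 (3E,6S,7R)-6,7-(isopropylidenedioxy)-1-(triisopropylsilyl)oct-3-en-1-yn-8-ol, via lithiated phosphonate 6 (not isolated)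
Conditions: 5 (2.5 equiv), LiN(SiMe3)2, THF, −78 °C; then 2, −78 °C → rt
Reagents that add atoms: none
Why: Horner–Wadsworth–Emmons olefination of the open-chain aldehyde in equilibrium with the lactol; silylpropargyl phosphonate anions give the E-enyne (about 10:1), and ring opening frees the C8 hydroxyl.

Step 4
Reactants: 7 (3E,6S,7R)-6,7-(isopropylidenedioxy)-1-(triisopropylsilyl)oct-3-en-1-yn-8-ol
Product: 8 (3S,4S,6S,7R)-3,4-epoxy-6,7-(isopropylidenedioxy)-1-(triisopropylsilyl)oct-1-yn-8-ol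
Conditions: L-fructose-derived Shi ketone (30 mol %), KHSO5 (as 2KHSO5·KHSO4·K2SO4), K2CO3, Bu4NHSO4, MeCN/CH2(OMe)2, aq. Na2B4O7/Na2EDTA buffer, 0 °C
Reagents that add atoms: potassium peroxymonosulfate [K+].[O-]S(=O)(=O)OO
Why: Shi asymmetric epoxidation of the only alkene; the L-ketone gives the mirror-image sense of the D-ketone (which gives R,R epoxides from trans-alkenes), so reagent control sets 3S,4S.

Step 5
Reactants: 9 (E)-1-bromopent-2-ene; 10 ethynylmagnesium bromide
Product: 11 (E)-hept-4-en-1-yne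
Conditions: CuCl (5 mol %), THF, 0 → 40 °C
Reagents that add atoms: none
Why: CuCl-catalysed coupling of an alkynyl Grignard reagent with a primary allylic bromide; attack at the α-carbon keeps the E geometry and gives the skipped enyne.

Step 6
Reactants: 8 (3S,4S,6S,7R)-3,4-epoxy-6,7-(isopropylidenedioxy)-1-(triisopropylsilyl)oct-1-yn-8-ol; 11 (E)-hept-4-en-1-yne
Product: 14 (3S,4S,6S,7R,12E)-3,4-epoxy-6,7-(isopropylidenedioxy)-1-(triisopropylsilyl)pentadec-12-ene-1,9-diyne, via primary triflate 12 (not isolated), via lithium heptenynide 13 (not isolated)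
Conditions: Tf2O, 2,6-lutidine, CH2Cl2, −78 °C; then 13 (from 11, n-BuLi, THF, −78 °C), DMPU, −78 → −30 °C
Reagents that add atoms: none
Why: SN2 alkylation of a lithium acetylide by a primary triflate, which at low temperature outruns attack on the disubstituted epoxide; no stereocentre is touched.

Step 7
Reactants: 14 (3S,4S,6S,7R,12E)-3,4-epoxy-6,7-(isopropylidenedioxy)-1-(triisopropylsilyl)pentadec-12-ene-1,9-diyne
Product: 16 (3S,4S,6S,7R,9Z,12E)-3,4-epoxy-6,7-(isopropylidenedioxy)pentadeca-9,12-dien-1-yne, via silylated dienyne 15 (not isolated)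
Conditions: H2 (1 atm), Pd/CaCO3 poisoned with Pb(OAc)2, quinoline, EtOAc, rt; filter; then Bu4NF, THF, 0 °C
Reagents that add atoms: none
Why: Lindlar semihydrogenation adds H2 syn to the dialkyl alkyne (9Z) while the bulky silyl-capped alkyne and the E-alkene are untouched; fluoride then removes the silyl group at a stage with nothing fluoride-sensitive present.

Step 8
Reactants: 16 (3S,4S,6S,7R,9Z,12E)-3,4-epoxy-6,7-(isopropylidenedioxy)pentadeca-9,12-dien-1-yne
Product: 18 (3S,4S,6S,7R,9S,10S,12E)-10-bromo-3,4:6,9-diepoxy-7-[(2-methoxypropan-2-yl)oxy]pentadec-12-en-1-yne (ring A bromo ether), via oxocarbenium ion 17 (not isolated)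
Conditions: NBS (1.05 equiv), MeOH (5 equiv), NaHCO3, CH2Cl2, −40 → −20 °C, dark
Reagents that add atoms: N-bromosuccinimide BrN1C(=O)CCC1=O; methanol CO
Why: 5-exo bromoetherification through an acetal oxygen (the reactivity used in n-pentenyl acetal activation): O6 opens the bromonium of the Z-alkene anti at C9 with the new side chain exo and trans to the acetal carbon on O6, hence cis to the C6 chain (9S,10S), and the 2-propylidene oxocarbenium left on O7 is trapped by MeOH as the 2-methoxypropan-2-yl (MOP) ether, so O7 is never free to open the epoxide; the Z-alkene reacts before the E-alkene because only it has 5-exo oxygen assistance.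

Step 9
Reactants: 18 (3S,4S,6S,7R,9S,10S,12E)-10-bromo-3,4:6,9-diepoxy-7-[(2-methoxypropan-2-yl)oxy]pentadec-12-en-1-yne
Product: 20 (3S,4S,6S,7R,9R,10S,12R,13S)-9-acetoxy-10,13-dibromo-3,4:6,12-diepoxy-7-[(2-methoxypropan-2-yl)oxy]pentadec-1-yne (oxocane ring B), via bicyclic oxonium ion 19 (not isolated)
Conditions: NBS (1.1 equiv), AcOH (2 equiv), Bu4NOAc (5 equiv), MeCN, −30 °C
Reagents that add atoms: N-bromosuccinimide BrN1C(=O)CCC1=O; acetic acid CC(=O)O
Why: Proposed new method: Br+ adds to the 12E alkene and the ring A oxygen closes 5-exo, anti, at C12 (12R,13S; bromopropyl group on the convex face, trans to C6 on oxygen) to give the cis-fused 1-oxoniabicyclo[3.3.0]octane 19, and free acetate at high concentration opens the shared C9–O bond by SN2 with inversion (9R, acetate cis to the C10 bromide) faster than the oxonium reverts to a bromonium, attack at C6 and C12 being slowed by the neighbouring MOP-oxy and branched bromopropyl groups; the closest known reaction type is ring-expanding bromoetherification of tetrahydrofurans through bicyclic oxonium ions opened by a tethered carbonate, together with bromonium-induced transannular oxonium formation–fragmentation with added carboxylate in larger cyclic ethers.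

Step 10
Reactants: 20 (3S,4S,6S,7R,9R,10S,12R,13S)-9-acetoxy-10,13-dibromo-3,4:6,12-diepoxy-7-[(2-methoxypropan-2-yl)oxy]pentadec-1-yne
Product: 22 (3S,4R,6S,7R,9R,10S,12R,13S)-9-acetoxy-10,13-dibromo-4,7:6,12-diepoxypentadec-1-yn-3-ol, via hydroxy epoxide 21 (not isolated)
Conditions: CSA (10 mol %), MeOH (5 equiv), CH2Cl2, 0 °C → rt
Reagents that add atoms: none
Why: Acid-catalysed transketalisation removes the MOP group and the freed C7 hydroxyl opens the trans-epoxide 5-exo at C4 with inversion (4R, cis-2,5 ring C, trans-fused to ring B) leaving the 3S alcohol; 6-endo attack at C3 is not favoured for an uncomplexed alkynyl epoxide, and the C9 acetate cannot migrate to O7 because the two are 1,3-trans.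

Step 11
Reactants: 22 (3S,4R,6S,7R,9R,10S,12R,13S)-9-acetoxy-10,13-dibromo-4,7:6,12-diepoxypentadec-1-yn-3-ol
Product: 23 (3R,4R,6S,7R,9R,10S,12R,13S)-9-acetoxy-3,10,13-tribromo-4,7:6,12-diepoxypentadec-1-yne (target)
Conditions: CBr4, PPh3, 2,6-lutidine, CH2Cl2, −20 → 0 °C
Reagents that add atoms: carbon tetrabromide BrC(Br)(Br)Br
Why: Appel reaction; bromide displaces the propargylic oxyphosphonium by SN2 with inversion (3S → 3R), and the low temperature without copper avoids SN2′ formation of a bromoallene.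

## Compound list

1 | 2-deoxy-D-ribose (open-chain form shown; sold as the pyranose) | O=CC[C@H](O)[C@H](O)CO | starting material
2 | 3,4-O-isopropylidene-2-deoxy-D-ribopyranose | OC1C[C@@H]2OC(C)(C)O[C@@H]2CO1 | intermediate
3 | (3-bromoprop-1-yn-1-yl)triisopropylsilane | BrCC#C[Si](C(C)C)(C(C)C)C(C)C | starting material
4 | triethyl phosphite | CCOP(OCC)OCC | starting material
5 | diethyl [3-(triisopropylsilyl)prop-2-yn-1-yl]phosphonate | CCOP(=O)(CC#C[Si](C(C)C)(C(C)C)C(C)C)OCC | intermediate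
6 | lithiated phosphonate (lithium salt of 5) | [Li+].CCOP(=O)(OCC)[CH-]C#C[Si](C(C)C)(C(C)C)C(C)C | intermediate
7 | (3E,6S,7R)-6,7-(isopropylidenedioxy)-1-(triisopropylsilyl)oct-3-en-1-yn-8-ol | OC[C@H]1OC(C)(C)O[C@H]1C/C=C/C#C[Si](C(C)C)(C(C)C)C(C)C | intermediate
8 | (3S,4S,6S,7R)-3,4-epoxy-6,7-(isopropylidenedioxy)-1-(triisopropylsilyl)oct-1-yn-8-ol | OC[C@H]1OC(C)(C)O[C@H]1C[C@@H]2O[C@H]2C#C[Si](C(C)C)(C(C)C)C(C)C | intermediate
9 | (E)-1-bromopent-2-ene | CC/C=C/CBr | starting material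
10 | ethynylmagnesium bromide | C#C[Mg]Br | starting material
11 | (E)-hept-4-en-1-yne | C#CC/C=C/CC | intermediate
12 | C8 trifluoromethanesulfonate of 8 | O=S(=O)(OC[C@H]1OC(C)(C)O[C@H]1C[C@@H]2O[C@H]2C#C[Si](C(C)C)(C(C)C)C(C)C)C(F)(F)F | intermediate
13 | lithium (E)-hept-4-en-1-yn-1-ide | [Li]C#CC/C=C/CC | intermediate
14 | (3S,4S,6S,7R,12E)-3,4-epoxy-6,7-(isopropylidenedioxy)-1-(triisopropylsilyl)pentadec-12-ene-1,9-diyne | CC/C=C/CC#CC[C@H]1OC(C)(C)O[C@H]1C[C@@H]2O[C@H]2C#C[Si](C(C)C)(C(C)C)C(C)C | intermediate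
15 | (3S,4S,6S,7R,9Z,12E)-3,4-epoxy-6,7-(isopropylidenedioxy)-1-(triisopropylsilyl)pentadeca-9,12-dien-1-yne | CC/C=C/C/C=C\C[C@H]1OC(C)(C)O[C@H]1C[C@@H]2O[C@H]2C#C[Si](C(C)C)(C(C)C)C(C)C | intermediate
16 | (3S,4S,6S,7R,9Z,12E)-3,4-epoxy-6,7-(isopropylidenedioxy)pentadeca-9,12-dien-1-yne | CC/C=C/C/C=C\C[C@H]1OC(C)(C)O[C@H]1C[C@@H]2O[C@H]2C#C | intermediate
17 | ring A bromo ether carrying the 2-propylidene oxocarbenium on O7 (succinimidate salt) | C#C[C@@H]1O[C@H]1C[C@@H]2O[C@H]([C@@H](Br)C/C=C/CC)C[C@H]2[O+]=C(C)C.O=C1CCC(=O)[N-]1 | intermediate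
18 | (3S,4S,6S,7R,9S,10S,12E)-10-bromo-3,4:6,9-diepoxy-7-[(2-methoxypropan-2-yl)oxy]pentadec-12-en-1-yne | C#C[C@@H]1O[C@H]1C[C@@H]2O[C@H]([C@@H](Br)C/C=C/CC)C[C@H]2OC(C)(C)OC | intermediate
19 | cis-fused bicyclic oxonium ion with O6 bonded to C6, C9 and C12 (acetate salt) | C#C[C@@H]1O[C@H]1C[C@@H]2[O+]3[C@@H](C[C@H]2OC(C)(C)OC)[C@@H](Br)C[C@@H]3[C@@H](Br)CC.CC(=O)[O-] | intermediate
20 | (3S,4S,6S,7R,9R,10S,12R,13S)-9-acetoxy-10,13-dibromo-3,4:6,12-diepoxy-7-[(2-methoxypropan-2-yl)oxy]pentadec-1-yne | C#C[C@@H]1O[C@H]1C[C@@H]2O[C@@H]([C@@H](Br)CC)C[C@H](Br)[C@H](OC(C)=O)C[C@H]2OC(C)(C)OC | intermediate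
21 | (3S,4S,6S,7R,9R,10S,12R,13S)-9-acetoxy-10,13-dibromo-3,4:6,12-diepoxypentadec-1-yn-7-ol | C#C[C@@H]1O[C@H]1C[C@@H]2O[C@@H]([C@@H](Br)CC)C[C@H](Br)[C@H](OC(C)=O)C[C@H]2O | intermediate
22 | (3S,4R,6S,7R,9R,10S,12R,13S)-9-acetoxy-10,13-dibromo-4,7:6,12-diepoxypentadec-1-yn-3-ol | C#C[C@H](O)[C@H]1C[C@@H]2O[C@@H]([C@@H](Br)CC)C[C@H](Br)[C@H](OC(C)=O)C[C@H]2O1 | intermediate
23 | (3R,4R,6S,7R,9R,10S,12R,13S)-9-acetoxy-3,10,13-tribromo-4,7:6,12-diepoxypentadec-1-yne | C#C[C@@H](Br)[C@H]1C[C@@H]2O[C@@H]([C@@H](Br)CC)C[C@H](Br)[C@H](OC(C)=O)C[C@H]2O1 | target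

## Step count and risks

Total step count: 11 (steps 2 and 5 are side branches). Longest linear sequence: 9 steps (1, 3, 4, 6, 7, 8, 9, 10, 11).

**Step 9 (the proposed new step).** The three carbons on the oxonium oxygen are electronically similar, so acetate may open 19 at C12 or C6 instead of C9, or 19 may revert to a bromonium and give trans bromo acetates. The fallback uses known reactions only; it sets out from 18 and comes back at 23.
- Zinc dust in ethanol eliminates the β-bromo ether and gives the mono-protected dienol F1 (Z-alkene restored, O6–H free).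
- 2,4,4,6-Tetrabromocyclohexa-2,5-dienone in CH2Cl2 closes the eight-membered ring directly at C12 (biomimetic bromoetherification, low-yielding; the five-membered by-product is returned to the dienol with zinc) and gives the bromo oxocene F2.
- CSA/MeOH removes the MOP group and closes ring C as in step 10, giving the bicyclic propargylic alcohol F3.
- CBr4/PPh3 gives the propargylic bromide F4.
- Dimethyldioxirane gives the 9,10-epoxide F5.
- Aqueous HClO4 in THF gives the trans-9,10-diol F6, separated from its 9S,10S isomer.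
- Trimethyl orthoacetate/PPTS, then acetyl bromide, converts the diol through the cyclic acetoxonium ion, opened by bromide with inversion at C10, into 23.

**Step 8.** The acetal oxygen O7 may instead close 5-endo at C10, or O6 may attack the other alkene face and give the 9R,10R isomer. The fallback postpones the epoxide and cyclises the free diol; it sets out from 7 and comes back at 20.
- Triflation and alkylation with 13 as in step 6 give the enediyne F7.
- Semihydrogenation and desilylation as in step 7 give the trienyne acetonide F8.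
- Aqueous AcOH gives the free trienyne diol F9.
- NBS with a BINOL-derived chiral phosphoric acid (catalyst-controlled 5-exo bromocycloetherification of a Z-4-alkenol by the C6 hydroxyl) gives the hydroxy bromo oxolane F10.
- 2-Methoxypropene/PPTS gives the MOP ether F11.
- The conditions of step 9 give the enyne oxocane F12.
- Shi epoxidation as in step 4 (the enyne alkene is now the only alkene) gives 20.

**Step 6.** The triflate next to an acetal and an epoxide is fragile, and the doubly activated CH2 of 13 can isomerise under base. The fallback moves the sp3 alkylation to the smallest nucleophile and makes the C10–C11 bond afterwards; it sets out from 8 and comes back at 14.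
- The triflate of 8 is treated with lithium acetylide (from acetylene and n-BuLi, THF/DMPU, −78 °C) to give the terminal diyne F13.
- F13 is coupled with 9 (CuI, NaI, K2CO3, DMF, rt) to give 14.

## Further compounds

F1 | step 9 | (3S,4S,6S,7R,9Z,12E)-3,4-epoxy-7-[(2-methoxypropan-2-yl)oxy]pentadeca-9,12-dien-1-yn-6-ol | CC/C=C/C/C=C\C[C@@H](OC(C)(C)OC)[C@@H](O)C[C@@H]1O[C@H]1C#C
F2 | step 9 | (3S,4S,6S,7R,9Z,12R,13S)-13-bromo-3,4:6,12-diepoxy-7-[(2-methoxypropan-2-yl)oxy]pentadec-9-en-1-yne | C#C[C@@H]1O[C@H]1C[C@@H]2O[C@@H]([C@@H](Br)CC)C/C=C\C[C@H]2OC(C)(C)OC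
F3 | step 9 | (3S,4R,6S,7R,9Z,12R,13S)-13-bromo-4,7:6,12-diepoxypentadec-9-en-1-yn-3-ol | C#C[C@H](O)[C@H]1C[C@@H]2O[C@@H]([C@@H](Br)CC)C/C=C\C[C@H]2O1
F4 | step 9 | (3R,4R,6S,7R,9Z,12R,13S)-3,13-dibromo-4,7:6,12-diepoxypentadec-9-en-1-yne | C#C[C@@H](Br)[C@H]1C[C@@H]2O[C@@H]([C@@H](Br)CC)C/C=C\C[C@H]2O1
F5 | step 9 | (3R,4R,6S,7R,9R,10S,12R,13S)-3,13-dibromo-4,7:6,12:9,10-triepoxypentadec-1-yne | C#C[C@@H](Br)[C@H]1C[C@@H]2O[C@@H]([C@@H](Br)CC)C[C@@H]3O[C@@H]3C[C@H]2O1
F6 | step 9 | (3R,4R,6S,7R,9R,10R,12R,13S)-3,13-dibromo-4,7:6,12-diepoxypentadec-1-yne-9,10-diol | C#C[C@@H](Br)[C@H]1C[C@@H]2O[C@@H]([C@@H](Br)CC)C[C@@H](O)[C@H](O)C[C@H]2O1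
F7 | step 8 | (3E,6S,7R,12E)-6,7-(isopropylidenedioxy)-1-(triisopropylsilyl)pentadeca-3,12-diene-1,9-diyne | CC/C=C/CC#CC[C@H]1OC(C)(C)O[C@H]1C/C=C/C#C[Si](C(C)C)(C(C)C)C(C)C
F8 | step 8 | (3E,6S,7R,9Z,12E)-6,7-(isopropylidenedioxy)pentadeca-3,9,12-trien-1-yne | CC/C=C/C/C=C\C[C@H]1OC(C)(C)O[C@H]1C/C=C/C#C
F9 | step 8 | (3E,6S,7R,9Z,12E)-pentadeca-3,9,12-trien-1-yne-6,7-diol | CC/C=C/C/C=C\C[C@@H](O)[C@@H](O)C/C=C/C#C
F10 | step 8 | (3E,6S,7R,9S,10S,12E)-10-bromo-6,9-epoxypentadeca-3,12-dien-1-yn-7-ol | C#C/C=C/C[C@@H]1O[C@H]([C@@H](Br)C/C=C/CC)C[C@H]1O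
F11 | step 8 | (3E,6S,7R,9S,10S,12E)-10-bromo-6,9-epoxy-7-[(2-methoxypropan-2-yl)oxy]pentadeca-3,12-dien-1-yne | C#C/C=C/C[C@@H]1O[C@H]([C@@H](Br)C/C=C/CC)C[C@H]1OC(C)(C)OC
F12 | step 8 | (3E,6S,7R,9R,10S,12R,13S)-9-acetoxy-10,13-dibromo-6,12-epoxy-7-[(2-methoxypropan-2-yl)oxy]pentadec-3-en-1-yne | C#C/C=C/C[C@@H]1O[C@@H]([C@@H](Br)CC)C[C@H](Br)[C@H](OC(C)=O)C[C@H]1OC(C)(C)OC
F13 | step 6 | (3S,4S,6S,7R)-3,4-epoxy-6,7-(isopropylidenedioxy)-1-(triisopropylsilyl)deca-1,9-diyne | C#CC[C@H]1OC(C)(C)O[C@H]1C[C@@H]2O[C@H]2C#C[Si](C(C)C)(C(C)C)C(C)C
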